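**Strategy**

Ring B is disconnected at C7–C8 and C9–C10. The feature exploited is that C10, the fully substituted A/B junction, and C6, the future acetoxy carbon, are the terminus and the oxygenated 2-position of one silyloxy diene, C10=C5–C6=C7, which contains the ring A double bond. (E)-But-2-enal brings C8, C9, the C17 methyl and C11. A single catalytic, enantioselective [4+2] thus closes ring B, forms both C–C bonds, sets C10 permanently and leaves C6 as a masked ketone. Its precursor is the TBS enol ether of 1-(2,6,6-trimethylcyclohexenyl)ethanone, three steps from β-cyclocitral. C5–C9 are then set by substrate control.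

Key step: step 4

Remark 1: terpenoid numbering is used (decalin C1–C10, C11 on C9, C17 on C8, C18/C19 on C4, C20 on C10, side chain C11–C14); β is the face of C20, α the opposite face.

Remark 2: an equatorial 9β-formyl group is gauche to both the 8β- and the 10β-methyl group and is not assumed to be the thermodynamic epimer, so C9 is inverted by kinetic protonation (step 5), not by equilibration.

**Route**

Step 1
Reactants: 1 β-cyclocitral; 2 methylmagnesium bromide
Product: 3 1-(2,6,6-trimethylcyclohex-1-en-1-yl)ethan-1-ol (racemic)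
Conditions: MeMgBr, THF, 0 °C; aq. NH4Cl
Reagents that add atoms: methylmagnesium bromide, C[Mg]Br
Why: Grignard 1,2-addition to the aldehyde gives the secondary allylic alcohol, whose new stereocentre need not be controlled because step 2 removes it.

Step 2
Reactants: 3 1-(2,6,6-trimethylcyclohex-1-en-1-yl)ethan-1-ol
Product: 4 1-(2,6,6-trimethylcyclohex-1-en-1-yl)ethan-1-one
Conditions: DMP (Dess–Martin periodinane), CH2Cl2, rt
Reagents that add atoms: none
Why: Dess–Martin oxidation converts the secondary allylic alcohol into the methyl ketone under neutral conditions that do not move the tetrasubstituted double bond.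

Step 3
Reactants: 4 1-(2,6,6-trimethylcyclohex-1-en-1-yl)ethan-1-one
Product: 5 tert-butyldimethyl{[1-(2,6,6-trimethylcyclohex-1-en-1-yl)ethenyl]oxy}silane (diene C10=C5–C6(OTBS)=C7)
Conditions: TBSOTf, Et3N, CH2Cl2, 0 °C
Reagents that add atoms: tert-butyldimethylsilyl trifluoromethanesulfonate, CC(C)(C)[Si](C)(C)OS(=O)(=O)C(F)(F)F
Why: Soft enolisation (silyl triflate and amine) of a methyl ketone whose only α-hydrogens sit on the methyl group is the standard silyl enol ether formation leading to 2-silyloxy-1,3-dienes, and the twisted enone disfavours γ-deprotonation.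

Step 4
Reactants: 5 tert-butyldimethyl{[1-(2,6,6-trimethylcyclohex-1-en-1-yl)ethenyl]oxy}silane; 6 (E)-but-2-enal
Product: 7 endo adduct, 6-(tert-butyldimethylsilyloxy)drim-5-en-11-al with 8β-methyl (8α-H), 9α-formyl (9β-H) and 10β-methyl
Conditions: (3aR)-1-(2-methylphenyl)-3,3-diphenyltetrahydro-1H,3H-pyrrolo[1,2-c][1,3,2]oxazaborole (20 mol %), HN(SO2CF3)2 (18 mol %), CH2Cl2, −78 → −20 °C; Et3N quench
Reagents that add atoms: none
Why: Proposed new method: the N-protonated oxazaborolidine should bind the formyl oxygen of 6 (formyl C–H···O contact, s-trans enal stacked on an aryl group) and leave the Si face of C9 open, so that a concerted, asynchronous, normal-demand [4+2] begins at the nucleophilic enol-ether terminus C7 (bond to the β-carbon C8) and ends with C10 bonding to the α-carbon C9; the closest known reaction type is the oxazaborolidinium-catalysed enantioselective Diels–Alder addition of 2-silyloxy-1,3-dienes to α,β-enals, here extended to a diene whose reacting terminus is fully substituted, a class so far cyclised only thermally or with achiral Lewis acids. Ring B is closed by intermolecular [4+2] cycloaddition, both σ bonds (C7–C8 and C9–C10) forming suprafacially on diene and dienophile. C10 is set by the catalyst-controlled enal face together with the endo orientation of the formyl group, which places CHO anti to the inward methyl C20 (10β-Me, 9α-CHO), and C8 follows from the E geometry of 6 (methyl trans to formyl, 8β-Me). Regioselectivity is needed and is secured twice, by the 6-silyloxy group (formyl para to oxygen) and by the alkyl groups on C10 (formyl ortho); enantioselectivity is needed and comes only from the catalyst, whose (3aR) antipode is chosen from the pre-transition-state model. Ring A locks the C10=C5 geometry, and a slight deficit of HN(SO2CF3)2 relative to the oxazaborolidine keeps free acid away from the silyl enol ethers.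

Step 5
Reactants: 7 endo adduct (9α-formyl)
Product: 9 C9-epimerised aldehyde [6-(tert-butyldimethylsilyloxy)drim-5-en-11-al; 8β-methyl; 9β-formyl; 10β-methyl], via potassium enolate 8 (not isolated)
Conditions: KH, THF, 0 °C; then cannulated into AcOH/THF, −78 °C
Reagents that add atoms: none
Why: Irreversible enolisation of the α-branched aldehyde followed by kinetic protonation of the exocyclic enolate (contra-thermodynamic epimerisation) should deliver the proton to C9 from the α face, opposite the 8β- and 10β-methyl groups that flank it, giving 9α-H and hence the 9β-formyl group.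

Step 6
Reactants: 9 C9-epimerised aldehyde
Product: 11 hydroxy ketone [11-hydroxy-8β-methyl-5α-driman-6-one; 9β-CH2OH; 10β-methyl], via hydroxy enol ether 10 (not isolated)
Conditions: NaBH4, MeOH/THF, −20 °C; then 1 M HCl, THF, rt
Reagents that add atoms: none
Why: Borohydride reduction of the aldehyde freezes C9, and acid hydrolysis of the silyl enol ether then protonates C5 from the less hindered α face, which is also the thermodynamic trans ring fusion reached by acid-mediated enolisation.

Step 7
Reactants: 11 hydroxy ketone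
Product: 12 11-(tert-butyldimethylsilyloxy)-8β-methyl-5α-driman-6-one
Conditions: TBSCl, imidazole, DMF, rt
Reagents that add atoms: tert-butyldimethylsilyl chloride, CC(C)(C)[Si](C)(C)Cl
Why: Standard silylation of the primary alcohol masks C11–OH for the enolate, oxidation and acylation steps that follow.

Step 8
Reactants: 12 11-(tert-butyldimethylsilyloxy)-8β-methyl-5α-driman-6-one
Product: 14 enone [11-(tert-butyldimethylsilyloxy)drim-7-en-6-one; 5α-H; 9α-H], via silyl enol ether 13 (not isolated)
Conditions: Me3SiCl, LiN(iPr)2, THF, −78 °C (in situ trapping); evaporation; Pd(OAc)2 (1.1 equiv), MeCN, rt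
Reagents that add atoms: none
Why: In this Saegusa–Ito dehydrogenation kinetic deprotonation occurs at the C7 methylene and not at the hindered C5 methine, and the palladium enolate can only eliminate the 8α-hydrogen, so the Δ7-6-one should form and C8 becomes trigonal.

Step 9
Reactants: 14 enone
Product: 15 7α,8α-epoxy-11-(tert-butyldimethylsilyloxy)driman-6-one (8β-methyl)
Conditions: 30 % H2O2, NaOH, MeOH, 0 °C → rt
Reagents that add atoms: hydrogen peroxide, OO
Why: Weitz–Scheffer nucleophilic epoxidation of the β-methyl enone should add hydroperoxide to C8 from the α face, anti to the axial 10β-methyl group, so that the epoxide oxygen is α at C7 and C8 and the C17 methyl stays β.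

Step 10
Reactants: 15 epoxy ketone
Product: 16 11-(tert-butyldimethylsilyloxy)drim-6-en-8α-ol (8β-methyl)
Conditions: N2H4·H2O, AcOH (cat.), MeOH, 0 °C → rt
Reagents that add atoms: none
Why: In the Wharton transposition the epoxy hydrazone collapses to a vinyl diazene that loses N2, which moves the double bond to C6=C7 and leaves the C8–O bond untouched, so the tertiary alcohol keeps the α configuration of the epoxide.

Step 11
Reactants: 16 allylic alcohol
Product: 17 11-(tert-butyldimethylsilyloxy)drimane-6α,7α,8α-triol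
Conditions: OsO4 (cat.), N-methylmorpholine N-oxide, acetone/H2O, rt
Reagents that add atoms: osmium tetroxide, O=[Os](=O)(=O)=O; N-methylmorpholine N-oxide, C[N+]1([O-])CCOCC1; water, O
Why: Upjohn dihydroxylation (suprafacial addition of OsO4) should take place on the α face, which is free of the axial 4β-, 8β- and 10β-methyl groups, and so sets 6α-OH and 7α-OH together.

Step 12
Reactants: 17 triol
Product: 18 6α-acetoxy-11-(tert-butyldimethylsilyloxy)drimane-7α,8α-diol
Conditions: Ac2O (1.2 equiv), pyridine, CH2Cl2, 0 °C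
Reagents that add atoms: acetic anhydride, CC(=O)OC(C)=O
Why: Regioselective acetylation is expected at the equatorial secondary 6α-hydroxyl, because the axial 7α-hydroxyl next to the fully substituted C8 and the tertiary 8α-hydroxyl acylate much more slowly.

Step 13
Reactants: 18 monoacetate
Product: 19 6α-acetoxy-8α-hydroxy-11-(tert-butyldimethylsilyloxy)driman-7-one
Conditions: DMP, pyridine, CH2Cl2, 0 °C → rt
Reagents that add atoms: none
Why: Dess–Martin oxidation of the only remaining secondary alcohol should give the 7-ketone without cleaving the tertiary α-ketol and without disturbing the equatorial, configurationally stable 6α-acetate.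

Step 14
Reactants: 19 7-ketone
Product: 20 6α-acetoxy-11-(tert-butyldimethylsilyloxy)drimane-7β,8α-diol
Conditions: NaBH4, CeCl3·7H2O, MeOH, −78 °C; AcOH quench
Reagents that add atoms: none
Why: In this Luche reduction axial hydride attack from the α face, where only 5α-H and 9α-H are 1,3-diaxial, should give the equatorial 7β-alcohol and complete the net inversion at C7, while low temperature and the acidic quench suppress acetyl migration.

Step 15
Reactants: 20 7β-alcohol
Product: 21 6α-acetoxydrimane-7β,8α,11-triol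
Conditions: HF·pyridine, pyridine, THF, 0 °C → rt
Reagents that add atoms: none
Why: Fluoride-mediated desilylation of the primary silyl ether under weakly acidic conditions avoids the base-induced shift of the acetyl group from O6 to O7.

Step 16
Reactants: 21 triol monoacetate
Product: 22 6α-acetoxy-7β,8α-dihydroxydriman-11-al
Conditions: TEMPO (cat.), PhI(OAc)2, CH2Cl2, rt
Reagents that add atoms: none
Why: The oxoammonium (TEMPO) oxidation is selective for the primary alcohol beside secondary and tertiary hydroxyls and stops at the aldehyde under neutral conditions that the β-hydroxy aldehyde should tolerate.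

Step 17
Reactants: 22 6α-acetoxy-7β,8α-dihydroxydriman-11-al; 23 1-(triphenyl-λ5-phosphanylidene)propan-2-one
Product: 24 target, (3E)-4-[(1R,2S,3S,4R,4aS,8aS)-4-acetoxy-2,3-dihydroxy-2,5,5,8a-tetramethyldecahydronaphthalen-1-yl]but-3-en-2-one
Conditions: 23, toluene, 70 °C
Reagents that add atoms: 1-(triphenyl-λ5-phosphanylidene)propan-2-one, CC(=O)C=P(c1ccccc1)(c1ccccc1)c1ccccc1
Why: Wittig olefination with a stabilised, non-basic ylide should give the (E)-enone selectively and add C12–C14 without retro-aldol cleavage or epimerisation at C9.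

**Compound list**

1 | β-cyclocitral (2,6,6-trimethylcyclohex-1-ene-1-carbaldehyde) | CC1=C(C=O)C(C)(C)CCC1 | starting material
2 | methylmagnesium bromide | C[Mg]Br | starting material
3 | 1-(2,6,6-trimethylcyclohex-1-en-1-yl)ethan-1-ol (racemic) | CC(O)C1=C(C)CCCC1(C)C | intermediate
4 | 1-(2,6,6-trimethylcyclohex-1-en-1-yl)ethan-1-one | CC(=O)C1=C(C)CCCC1(C)C | intermediate
5 | tert-butyldimethyl{[1-(2,6,6-trimethylcyclohex-1-en-1-yl)ethenyl]oxy}silane | C=C(O[Si](C)(C)C(C)(C)C)C1=C(C)CCCC1(C)C | intermediate
6 | (E)-but-2-enal | C/C=C/C=O | starting material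
7 | endo adduct, 6-(tert-butyldimethylsilyloxy)drim-5-en-11-al, 8β-Me, 9α-CHO, 10β-Me | O=C[C@@H]1[C@@H](C)CC(O[Si](C)(C)C(C)(C)C)=C2C(C)(C)CCC[C@@]21C | intermediate
8 | potassium C9=C11 enolate of 7 | [K+].[O-]C=C1[C@@H](C)CC(O[Si](C)(C)C(C)(C)C)=C2C(C)(C)CCC[C@@]21C | intermediate (not isolated)
9 | 6-(tert-butyldimethylsilyloxy)drim-5-en-11-al, 8β-Me, 9β-CHO, 10β-Me | O=C[C@H]1[C@@H](C)CC(O[Si](C)(C)C(C)(C)C)=C2C(C)(C)CCC[C@@]21C | intermediate
10 | 6-(tert-butyldimethylsilyloxy)drim-5-en-11-ol, 8β-Me, 9β-CH2OH | OC[C@H]1[C@@H](C)CC(O[Si](C)(C)C(C)(C)C)=C2C(C)(C)CCC[C@@]21C | intermediate (not isolated)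
11 | 11-hydroxy-8β-methyl-5α-driman-6-one (9β-CH2OH) | OC[C@H]1[C@@H](C)CC(=O)[C@H]2C(C)(C)CCC[C@@]21C | intermediate
12 | 11-(tert-butyldimethylsilyloxy)-8β-methyl-5α-driman-6-one | CC(C)(C)[Si](C)(C)OC[C@H]1[C@@H](C)CC(=O)[C@H]2C(C)(C)CCC[C@@]21C | intermediate
13 | Δ6 trimethylsilyl enol ether of 12 | CC(C)(C)[Si](C)(C)OC[C@H]1[C@@H](C)C=C(O[Si](C)(C)C)[C@H]2C(C)(C)CCC[C@@]21C | intermediate (not isolated)
14 | 11-(tert-butyldimethylsilyloxy)drim-7-en-6-one (5α-H, 9α-H) | CC(C)(C)[Si](C)(C)OC[C@H]1C(C)=CC(=O)[C@H]2C(C)(C)CCC[C@@]21C | intermediate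
15 | 7α,8α-epoxy-11-(tert-butyldimethylsilyloxy)driman-6-one | CC(C)(C)[Si](C)(C)OC[C@H]1[C@]3(C)O[C@@H]3C(=O)[C@H]2C(C)(C)CCC[C@@]21C | intermediate
16 | 11-(tert-butyldimethylsilyloxy)drim-6-en-8α-ol | CC(C)(C)[Si](C)(C)OC[C@H]1[C@](C)(O)C=C[C@H]2C(C)(C)CCC[C@@]21C | intermediate
17 | 11-(tert-butyldimethylsilyloxy)drimane-6α,7α,8α-triol | CC(C)(C)[Si](C)(C)OC[C@H]1[C@](C)(O)[C@H](O)[C@H](O)[C@H]2C(C)(C)CCC[C@@]21C | intermediate
18 | 6α-acetoxy-11-(tert-butyldimethylsilyloxy)drimane-7α,8α-diol | CC(C)(C)[Si](C)(C)OC[C@H]1[C@](C)(O)[C@H](O)[C@H](OC(C)=O)[C@H]2C(C)(C)CCC[C@@]21C | intermediate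
19 | 6α-acetoxy-8α-hydroxy-11-(tert-butyldimethylsilyloxy)driman-7-one | CC(C)(C)[Si](C)(C)OC[C@H]1[C@](C)(O)C(=O)[C@H](OC(C)=O)[C@H]2C(C)(C)CCC[C@@]21C | intermediate
20 | 6α-acetoxy-11-(tert-butyldimethylsilyloxy)drimane-7β,8α-diol | CC(C)(C)[Si](C)(C)OC[C@H]1[C@](C)(O)[C@@H](O)[C@H](OC(C)=O)[C@H]2C(C)(C)CCC[C@@]21C | intermediate
21 | 6α-acetoxydrimane-7β,8α,11-triol | OC[C@H]1[C@](C)(O)[C@@H](O)[C@H](OC(C)=O)[C@H]2C(C)(C)CCC[C@@]21C | intermediate
22 | 6α-acetoxy-7β,8α-dihydroxydriman-11-al | O=C[C@H]1[C@](C)(O)[C@@H](O)[C@H](OC(C)=O)[C@H]2C(C)(C)CCC[C@@]21C | intermediate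
23 | 1-(triphenyl-λ5-phosphanylidene)propan-2-one | CC(=O)C=P(c1ccccc1)(c1ccccc1)c1ccccc1 | starting material
24 | CNP0136046.1, (3E)-4-[(1R,2S,3S,4R,4aS,8aS)-4-acetoxy-2,3-dihydroxy-2,5,5,8a-tetramethyldecahydronaphthalen-1-yl]but-3-en-2-one | CC(=O)/C=C/[C@H]1[C@](C)(O)[C@@H](O)[C@H](OC(C)=O)[C@H]2C(C)(C)CCC[C@@]21C | target

**Step count and risk**

Total step count: 17. Longest linear sequence: 17 steps (1 → 24); 2, 6 and 23 are purchased.

Steps most likely to fail:

1. Step 4 (Proposed new method). The congested diene may not reach a near-planar s-cis geometry inside the catalyst pocket, so the reaction may not turn over, may stop after the first C–C bond (Mukaiyama–Michael stage), or may proceed with low facial discrimination of the enal. The fallback uses known chemistry and accepts a resolution. It sets out from 5 and 6, which are combined under an achiral Lewis acid (Me2AlCl, CH2Cl2, −78 °C) or thermally to give the racemic endo adduct F1. Steps 5 and 6 are run unchanged on the racemate, through the racemic potassium enolate F2, the racemic 9β-aldehyde F3 and the racemic hydroxy enol ether F4, to the racemic hydroxy ketone F5. Acylation with (1S)-camphanic chloride (Et3N, 4-dimethylaminopyridine, CH2Cl2) gives the diastereomeric esters, the camphanate of 11 F6 and the camphanate of ent-11 F7, which are separated by crystallisation or chromatography. Methanolysis of F6 (K2CO3, MeOH) comes back to the route at compound 11.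

2. Step 5. Facial discrimination in the protonation of the enolate may be poor if ring B of the enolate adopts a conformation with the 8β-methyl equatorial, or the aldehyde may re-equilibrate during work-up. The fallback sets out from 7 and delivers the C9 hydrogen with a bulky borane instead of a proton donor. Enolate 8 is trapped with N-phenylbis(trifluoromethanesulfonimide) to give the enol triflate F8. Transfer hydrogenolysis (Pd(OAc)2, PPh3, HCO2H, Bu3N, DMF, 60 °C) gives the 9(11)-exocyclic methylene compound F9. Hydroboration with 9-borabicyclo[3.3.1]nonane, which should add B–H across the α face away from the two β-methyl groups, gives the alkylborane F10. Oxidation (NaBO3·4H2O, THF/H2O) comes back to the route at compound 10, which is carried through the acid stage of step 6.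

3. Step 10. Hydrazone formation at the hindered C6 carbonyl may be slow, and the vinyl diazene may be diverted before it loses nitrogen. The fallback sets out from 15 and removes the C6 oxygen by enol triflate reduction instead. Reductive opening of the epoxide Cα–O bond (SmI2, THF/MeOH, −90 °C) gives the β-hydroxy ketone F11. Kinetic deprotonation toward C7 (LiN(SiMe3)2, 2.2 equiv, THF, −78 °C) gives the dilithium alkoxide enolate F12, which is trapped with N-phenylbis(trifluoromethanesulfonimide) to give the Δ6-enol triflate F13. Transfer hydrogenolysis (Pd(OAc)2, PPh3, HCO2H, Bu3N, DMF, 60 °C) comes back to the route at compound 16.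

**Further compounds**

F1 | step 4 | racemic endo adduct (7 and its enantiomer) | O=C[C@@H]1[C@@H](C)CC(O[Si](C)(C)C(C)(C)C)=C2C(C)(C)CCC[C@@]21C.O=C[C@H]1[C@H](C)CC(O[Si](C)(C)C(C)(C)C)=C2C(C)(C)CCC[C@]21C
F2 | step 4 | racemic potassium enolate (8 and its enantiomer) | [K+].[O-]C=C1[C@@H](C)CC(O[Si](C)(C)C(C)(C)C)=C2C(C)(C)CCC[C@@]21C.[K+].[O-]C=C1[C@H](C)CC(O[Si](C)(C)C(C)(C)C)=C2C(C)(C)CCC[C@]21C
F3 | step 4 | racemic 9β-aldehyde (9 and its enantiomer) | O=C[C@H]1[C@@H](C)CC(O[Si](C)(C)C(C)(C)C)=C2C(C)(C)CCC[C@@]21C.O=C[C@@H]1[C@H](C)CC(O[Si](C)(C)C(C)(C)C)=C2C(C)(C)CCC[C@]21C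
F4 | step 4 | racemic hydroxy enol ether (10 and its enantiomer) | OC[C@H]1[C@@H](C)CC(O[Si](C)(C)C(C)(C)C)=C2C(C)(C)CCC[C@@]21C.OC[C@@H]1[C@H](C)CC(O[Si](C)(C)C(C)(C)C)=C2C(C)(C)CCC[C@]21C
F5 | step 4 | racemic hydroxy ketone (11 and its enantiomer) | OC[C@H]1[C@@H](C)CC(=O)[C@H]2C(C)(C)CCC[C@@]21C.OC[C@@H]1[C@H](C)CC(=O)[C@@H]2C(C)(C)CCC[C@]21C
F6 | step 4 | (1S)-camphanate of 11 | O=C(OC[C@H]1[C@@H](C)CC(=O)[C@H]2C(C)(C)CCC[C@@]21C)[C@@]34CC[C@@](C)(C(=O)O3)C4(C)C
F7 | step 4 | (1S)-camphanate of ent-11 | O=C(OC[C@@H]1[C@H](C)CC(=O)[C@@H]2C(C)(C)CCC[C@]21C)[C@@]34CC[C@@](C)(C(=O)O3)C4(C)C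
F8 | step 5 | C9=C11 enol triflate of 7 | O=S(=O)(OC=C1[C@@H](C)CC(O[Si](C)(C)C(C)(C)C)=C2C(C)(C)CCC[C@@]21C)C(F)(F)F
F9 | step 5 | 6-(tert-butyldimethylsilyloxy)-8β-methyldrima-5,9(11)-diene | C=C1[C@@H](C)CC(O[Si](C)(C)C(C)(C)C)=C2C(C)(C)CCC[C@@]21C
F10 | step 5 | 11-(9-borabicyclo[3.3.1]nonan-9-yl) derivative of the 9α-H silyl enol ether | C([C@H]1[C@@H](C)CC(O[Si](C)(C)C(C)(C)C)=C2C(C)(C)CCC[C@@]21C)B1C2CCCC1CCC2
F11 | step 10 | 8α-hydroxy-11-(tert-butyldimethylsilyloxy)-5α-driman-6-one | CC(C)(C)[Si](C)(C)OC[C@H]1[C@](C)(O)CC(=O)[C@H]2C(C)(C)CCC[C@@]21C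
F12 | step 10 | dilithium alkoxide Δ6-enolate of F11 | [Li+].[Li+].CC(C)(C)[Si](C)(C)OC[C@H]1[C@](C)([O-])C=C([O-])[C@H]2C(C)(C)CCC[C@@]21C
F13 | step 10 | 8α-hydroxy-11-(tert-butyldimethylsilyloxy)drim-6-en-6-yl trifluoromethanesulfonate | CC(C)(C)[Si](C)(C)OC[C@H]1[C@](C)(O)C=C(OS(=O)(=O)C(F)(F)F)[C@H]2C(C)(C)CCC[C@@]21C
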